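## Structural features

The target is a flavone in which ring A (benzene) and ring C (4-pyranone) are fused along C4a–C8a, and ring B, a 2,4-dihydroxyphenyl group, sits on C2. Ring A carries a methyl ether at C5, a free hydroxyl at C7, the ring oxygen O1 on C8a and a ten-carbon chain on C8; only C6 is unsubstituted. The chain is a hydrated lavandulyl unit, C8–CH2–CH(isopropenyl)–CH2–CH2–C(CH3)2OH, whose CH carbon is the only stereocentre (R), has no stereogenic neighbour and lies one CH2 away from ring A. The fragile groups are the 1,1-disubstituted alkene and the tertiary alcohol (both ionise in acid), the C7 hydroxyl (ortho to the chain, able to close a chroman on a cation from the alkene) and the allylic tertiary C–H of the stereocentre, which makes a carbonyl, radical or leaving group on the adjacent carbon a hazard. The real difficulty is to place chain, hydroxyl, methoxyl and ring oxygen on ring A without positional isomers, and to join a β-branched chiral chain to a carbon flanked by two oxygens without touching the stereocentre; (R)-limonene offers that stereocentre with one carbon too many on the arm that must become the benzylic CH2. The key step exploits the fact that C4 is a single carbonyl carbon between C4a of ring A and the C3=C2 unit bearing ring B, with O1 on the neighbouring C8a, so ring C is an aryl iodide carbon, one CO, a terminal arylacetylene and an ortho phenol oxygen. A 2-alkyl-5-methoxyresorcinol has a mirror plane through the alkyl-bearing carbon, so iodination at either free position gives one compound, and the iodine then decides which oxygen becomes O1.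

## Logic of the disconnections

**24 ⇒ 23.** The two acetal C–O bonds on the ring B oxygens are cut. Ring B must be masked while palladium is present, because a free hydroxyl ortho to an ethynyl group would cyclise; the C7 hydroxyl needs no mask. Nothing is gained in skeleton. The forward step must cleave two aryl acetals without protonating the alkene or ionising the tertiary alcohol.

**23 ⇒ 16 + 19 + 20.** The bonds C4a–C4, C4–C3 and O1–C2 are cut, which removes ring C and divides the molecule into two aromatic halves of similar size and a one-carbon unit. This is the most convergent cut and places ring formation after all chain chemistry. The forward step must insert 20 before the alkyne couples, must close 6-endo and not 5-exo, and must shed the two O-acyl groups of 16 in the flask (through 21 and 22).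

**16 ⇒ 14 (through 15).** The C4a–I bond and two O–acyl bonds are cut. Because 14 is symmetric, only one mono-iodide can form, and acylating both oxygens alike removes any need to tell O7 from O8a. The forward step must stop at one iodine and must substitute the ring faster than it attacks the alkene.

**14 ⇒ 13 ⇒ 12.** First the two acetal C–O bonds on ring A are cut, then one C–CH3 bond of the carbinol. Keeping the chain oxygen as a ketone until after the aryl–alkyl coupling avoids a free hydroxyl near an organometallic carbon and any cyclic ether formation on a primary iodide. The forward steps need a methyl nucleophile that adds without enolising, and an acid mild enough for the alkene and the tertiary alcohol.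

**12 ⇒ 6 + 10 (through 11).** The C8–CH2 bond is cut as a cross-coupling between an sp3 zinc carbon and an sp2 iodide. A polar displacement at this β-branched carbon, whose β-hydrogen is tertiary and allylic, would compete with elimination; a catalysed coupling does not. The cut separates ring A from the chain. It demands that 11 tolerate its own ketone and that the catalyst accept an aryl iodide with two ortho substituents.

**10 ⇒ 8 ⇒ 7 (through 9).** The C–I bond and then the two acetal C–O bonds are cut. The acetals protect and also direct metalation to the carbon between them; 7 is commercial and already carries the methyl ether destined for O5.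

**6 ⇒ 4 (through 5).** The C–I bond is exchanged for a C–CO2H bond. The stereocentre of 1 maps on that of 24 with the same sense (R in both) only if the ring CH2 next to the trisubstituted alkene becomes the benzylic carbon, and that arm is one carbon too long. Removing the extra carbon as CO2 keeps the CH2 and never places a carbonyl on the stereocentre. The forward step must trap a primary homoallyl radical with iodine before it can rearrange.

**4 ⇒ 3 ⇒ 1 (through 2).** The acid is taken back to the aldehyde, and the two carbonyl groups are rejoined as the ring alkene of 1. This reaches a cheap terpene that supplies stereocentre, isopropenyl group and methyl ketone in one piece. The cleavage must choose the trisubstituted ring alkene over the isopropenyl group, and the oxidation must touch only the aldehyde.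

**19 ⇒ 18 ⇒ 17.** The terminal alkyne carbon is removed and the two acetals are cut, leading to a commercial aldehyde. The homologation must run in a base that leaves aryl acetals alone.

## Other disconnections considered

**Alternative 1:** Ring A is taken apart at C8–C8a, C6–C7 and C4a–C8a. In the forward sense the chain-bearing siloxyalkyne A1 would be heated with 3-methoxycyclobutenone A2. Ring opening to a vinylketene, [2+2] addition to the alkyne, a second ring opening and a 6-electron closure would give phenol A3.
- In its favour: the crowded C8–CH2 bond is never made by coupling; the three ring A oxygens arrive already told apart (free at C8a, silylated at C7, methylated at C5); and all ten carbons of 1 are used, since the ester carbon of the chain becomes C8 and no decarboxylation is needed. On these three points it is better than the chosen plan.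
- Against it here: A1 needs an ester-to-ynolate homologation with strong lithium bases beside an isopropenyl group and is hydrolytically fragile; A2 is not a shelf compound; and A3 still lacks C4. Ring C would have to follow through a functionalisation that must distinguish C4a (ortho to the free hydroxyl) from C6 (para to it).
- Comparison: on structure it solves the ring A pattern more elegantly. On mechanism the pericyclic cascade should fix regiochemistry by polarity as firmly as the iodine does in the chosen plan (equal). On step economy it is longer, because it builds a ring that the chosen plan buys as 7 and then still needs an iodination and the same annulation.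

**Alternative 2:** Ring A is cut at C8–C8a and C4a–C5 and is built on a pyranone that already carries ring B. Diene A4, a 4-alkyl-1,1-dimethoxy-3-siloxybutadiene, would add to the sulfinyl-activated double bond of pyranone A5, its nucleophilic terminus bonding to C8a. Syn-elimination of the sulfinyl group and loss of one methoxyl would aromatise the adduct to A6.
- In its favour: rings B and C are made first on simple material; neither CO nor palladium is needed; the diene polarity places chain, hydroxyl and methoxyl at C8, C7 and C5 without any symmetry argument; and A6 is one deprotection from 24, which equals the chosen plan after the key step.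
- Against it here: A4 is a moisture-sensitive ketene acetal with a branched chiral substituent on its reacting terminus and would be slow in cycloaddition. It would have to be made by alkylation chemistry from the same iodide 6, so the carbon excision is not saved. The pyranone is a reluctant dienophile even with the sulfoxide, and A5 needs its own several-step preparation.
- Comparison: on structure both plans end in the right pattern (equal). On mechanism a thermal cycloaddition–elimination cascade at a hindered diene terminus is less predictable than oxidative addition at a C–I bond. On step economy it is several steps longer, since ring A is built and not bought.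

**Alternative 3:** Ring A is cut at C7–C8 and C5–C6. Pyranone ester A7 carries ring B, an ester on C4a and, on C8a, the chain lengthened by one CH2 (the future C8). It would be deprotonated at C8 with excess lithium amide base, C-acetylated, and closed by Claisen condensation of the methyl ketone on the ester to give A8.
- In its favour: one operation makes two C–C bonds and the ring from an acetyl unit; no transition metal is used; and the stereocentre is as remote from the chemistry as in the chosen plan (equal).
- Against it here: A8 is the 5,7-diol, whereas 24 needs a methyl group on O5 only. The chelated 5-hydroxyl is the less reactive one, so protection of O7, methylation and deprotection would be added. The C8 carbanion is secondary and hindered and would compete with O-acylation and attack on the ester, and A7 is itself a multi-step target.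
- Comparison: on structure it mismatches the O5/O7 differentiation that the chosen plan takes from 7. On mechanism vinylogous enolate acylation is harder to control than the palladium sequence. On step economy it is clearly longer.

Key step: step 12

Remark on the chemistry: both phenols of the ring A ortho-iodophenol 15 enter the key step as acetates (16), which diethylamine removes in the flask; the oxygen that closes ring C is still the phenol oxygen ortho to iodine, and no selective protection of O7 is needed.

## Route

Step 1
Reactants: 1 (R)-(+)-limonene
Product: 3 (3R)-6-oxo-3-(prop-1-en-2-yl)heptanal, via methoxy hydroperoxide 2 (not isolated)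
Conditions: O3 (1.0 equiv), CH2Cl2–MeOH, −78 °C; then Me2S, −78 °C → rt
Reagents that add atoms: ozone, [O-][O+]=O
Why: Ozonolysis (Criegee cleavage) with reductive work-up; the trisubstituted ring alkene is markedly more electron-rich than the isopropenyl group and should be consumed first when ozone is metered, methanol trapping the carbonyl oxide as 2. The stereocentre is not involved and stays R.

Step 2
Reactants: 3 (3R)-6-oxo-3-(prop-1-en-2-yl)heptanal
Product: 4 (3R)-6-oxo-3-(prop-1-en-2-yl)heptanoic acid
Conditions: NaClO2, NaH2PO4, 2-methyl-2-butene, t-BuOH–H2O, 0 °C → rt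
Reagents that add atoms: sodium chlorite, [Na+].[O-]Cl=O
Why: Pinnick oxidation; chlorite oxidises only the aldehyde and the alkene scavenger removes hypochlorous acid before it can reach the isopropenyl group. The stereocentre is β to the carbonyl and cannot epimerise.

Step 3
Reactants: 4 (3R)-6-oxo-3-(prop-1-en-2-yl)heptanoic acid
Product: 6 (5S)-5-(iodomethyl)-6-methylhept-6-en-2-one, via Barton ester 5 (not isolated)
Conditions: 2-mercaptopyridine N-oxide, DCC, CH2Cl2, 0 °C → rt, dark; then CHI3, hν (tungsten lamp), rt
Reagents that add atoms: iodoform, IC(I)I
Why: Barton decarboxylative iodination, a radical chain in which the primary radical formed from 5 by loss of CO2 takes iodine from CHI3. Iodine transfer should be far faster than 3-exo closure of the homoallyl radical, so the CH2 stays on the stereocentre; the descriptor becomes S only through the priority of iodine.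

Step 4
Reactants: 7 5-methoxyresorcinol
Product: 8 1-methoxy-3,5-bis(methoxymethoxy)benzene
Conditions: MOMCl, i-Pr2NEt, CH2Cl2, 0 °C → rt
Reagents that add atoms: chloromethyl methyl ether, COCCl
Why: O-Alkylation of both phenols to MOM acetals, chosen because they direct the metalation of step 5 and survive organozinc and Grignard reagents.

Step 5
Reactants: 8 1-methoxy-3,5-bis(methoxymethoxy)benzene
Product: 10 2-iodo-5-methoxy-1,3-bis(methoxymethoxy)benzene, via aryllithium 9 (not isolated)
Conditions: n-BuLi, THF, 0 °C; then I2, −78 °C → rt
Reagents that add atoms: iodine, II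
Why: Directed ortho-metalation; the carbon between the two chelating MOM ethers is the most acidic ring position, and 9 is quenched by iodine at that carbon.

Step 6
Reactants: 6 (5S)-5-(iodomethyl)-6-methylhept-6-en-2-one; 10 2-iodo-5-methoxy-1,3-bis(methoxymethoxy)benzene
Product: 12 (5R)-5-{[4-methoxy-2,6-bis(methoxymethoxy)phenyl]methyl}-6-methylhept-6-en-2-one, via alkylzinc iodide 11 (not isolated)
Conditions: Zn dust (activated with BrCH2CH2Br and Me3SiCl), THF, 35 °C; then 10, Pd(OAc)2 (2 mol %), SPhos (4 mol %), THF, rt → 45 °C
Reagents that add atoms: none
Why: Negishi coupling; zinc inserts into the primary C–I bond to give 11, which tolerates the ketone, and palladium with a bulky biarylphosphine couples primary alkylzinc halides with di-ortho-substituted aryl iodides while reductive elimination outruns β-hydride elimination. The stereocentre is β to zinc and is not touched; the descriptor returns to R by priority only.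

Step 7
Reactants: 12 (5R)-5-{[4-methoxy-2,6-bis(methoxymethoxy)phenyl]methyl}-6-methylhept-6-en-2-one
Product: 13 (5R)-5-{[4-methoxy-2,6-bis(methoxymethoxy)phenyl]methyl}-2,6-dimethylhept-6-en-2-ol
Conditions: MeMgBr, THF, −78 → 0 °C; aq NH4Cl
Reagents that add atoms: methylmagnesium bromide, C[Mg]Br
Why: Grignard addition to the methyl ketone; the new carbinol carbon bears two methyl groups and is not a stereocentre, and the aryl MOM ethers and the alkene are inert.

Step 8
Reactants: 13 (5R)-5-{[4-methoxy-2,6-bis(methoxymethoxy)phenyl]methyl}-2,6-dimethylhept-6-en-2-ol
Product: 14 2-[(2R)-5-hydroxy-5-methyl-2-(prop-1-en-2-yl)hexyl]-5-methoxybenzene-1,3-diol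
Conditions: p-TsOH·H2O (0.3 equiv), MeOH, 35 °C
Reagents that add atoms: none
Why: Acid-catalysed transacetalisation to methanol; MOM ethers on the electron-rich ring should cleave under conditions too mild to protonate the isopropenyl group or ionise the tertiary alcohol.

Step 9
Reactants: 14 2-[(2R)-5-hydroxy-5-methyl-2-(prop-1-en-2-yl)hexyl]-5-methoxybenzene-1,3-diol
Product: 16 2-[(2R)-5-hydroxy-5-methyl-2-(prop-1-en-2-yl)hexyl]-4-iodo-5-methoxy-1,3-phenylene diacetate, via iodoresorcinol 15 (not isolated)
Conditions: NIS (1.0 equiv), MeCN, −20 °C; then Ac2O, pyridine, 0 °C → rt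
Reagents that add atoms: N-iodosuccinimide, O=C1CCC(=O)N1I; acetic anhydride, CC(=O)OC(C)=O
Why: Electrophilic aromatic iodination followed by O-acetylation; the two free ring positions of 14 are equivalent and far more nucleophilic than the alkene, so one equivalent of NIS should give 15 alone. Both phenols are then acetylated without any need for selectivity, and the tertiary alcohol stays free in the absence of an acyl-transfer catalyst.

Step 10
Reactants: 17 2,4-dihydroxybenzaldehyde
Product: 18 2,4-bis(methoxymethoxy)benzaldehyde
Conditions: MOMCl, K2CO3, acetone, reflux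
Reagents that add atoms: chloromethyl methyl ether, COCCl
Why: O-Alkylation of both phenols; carbonate in hot acetone also reaches the hydrogen-bonded hydroxyl ortho to the aldehyde.

Step 11
Reactants: 18 2,4-bis(methoxymethoxy)benzaldehyde
Product: 19 1-ethynyl-2,4-bis(methoxymethoxy)benzene
Conditions: dimethyl (1-diazo-2-oxopropyl)phosphonate, K2CO3, MeOH, 0 °C → rt
Reagents that add atoms: dimethyl (1-diazo-2-oxopropyl)phosphonate, COP(=O)(OC)C(=[N+]=[N-])C(C)=O
Why: Seyferth–Gilbert homologation with the Ohira–Bestmann reagent; methanolysis frees the diazomethylphosphonate anion, which converts the aldehyde into the terminal alkyne in a base that leaves aryl MOM ethers intact.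

Step 12
Reactants: 16 2-[(2R)-5-hydroxy-5-methyl-2-(prop-1-en-2-yl)hexyl]-4-iodo-5-methoxy-1,3-phenylene diacetate; 19 1-ethynyl-2,4-bis(methoxymethoxy)benzene; 20 carbon monoxide
Product: 23 2-[2,4-bis(methoxymethoxy)phenyl]-7-hydroxy-8-[(2R)-5-hydroxy-5-methyl-2-(prop-1-en-2-yl)hexyl]-5-methoxy-4H-chromen-4-one, via ynone diacetate 21 (not isolated), via enaminone 22 (not isolated)
Conditions: PdCl2(PPh3)2 (5 mol %), thiourea (5 mol %), dppp (5 mol %), Et2NH, DBU, CO (1 atm), 40 °C
Reagents that add atoms: none
Why: Palladium-catalysed carbonylative Sonogashira coupling followed by annulation, the known carbonylative route from ortho-iodophenol acetates and terminal alkynes to flavones. Zerovalent palladium, formed from PdCl2(PPh3)2 under amine and CO, should insert into the C4a–I bond of 16, and 20 should insert to give an aroyl complex of divalent palladium; alkyne 19, deprotonated by the amine, is transferred to palladium and reductive elimination forms C4a–C4 and C4–C3 in ynone 21. Diethylamine then cleaves both aryl acetates and adds in conjugate fashion to give enaminone 22, and the freed C8a phenoxide attacks C2 and expels the amine. Ring C therefore closes by O1–C2 bond formation in the 6-endo mode (6-endo-trig addition–elimination on 22, the net 6-endo-dig hydroalkoxylation of the ynone). No stereocentre is formed, and the chain stereocentre is remote and not involved. The step needs CO insertion ahead of direct alkynylation and 6-endo in place of 5-exo (aurone) closure: the acetylated oxygen cannot cyclise until the ynone exists, the CO atmosphere and the crowded aryl–palladium favour insertion, and the amine relay through 22 leaves only C2 electrophilic. Regiochemistry on ring A is fixed by the iodine, since only the C8a oxygen is ortho to the new acyl group and the C7 oxygen is para to it. The mildly basic medium at 40 °C should leave the MOM ethers, the isopropenyl group and the tertiary alcohol unchanged.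

Step 13
Reactants: 23 2-[2,4-bis(methoxymethoxy)phenyl]-7-hydroxy-8-[(2R)-5-hydroxy-5-methyl-2-(prop-1-en-2-yl)hexyl]-5-methoxy-4H-chromen-4-one
Product: 24 2-(2,4-dihydroxyphenyl)-7-hydroxy-8-[(2R)-5-hydroxy-5-methyl-2-(prop-1-en-2-yl)hexyl]-5-methoxy-4H-chromen-4-one
Conditions: 3 M aq HCl, MeOH–THF, 40 °C
Reagents that add atoms: none
Why: Acid-catalysed cleavage of the two aryl MOM ethers; only two acetals remain, so exposure can be kept short and the reaction stopped at full conversion to protect the isopropenyl group and the tertiary alcohol.

## Compound list

1 | (R)-(+)-limonene | C=C(C)[C@@H]1CCC(C)=CC1 | starting material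
2 | (3R)-6-hydroperoxy-6-methoxy-3-(prop-1-en-2-yl)heptanal (C6 unassigned; not isolated) | C=C(C)[C@@H](CC=O)CCC(C)(OC)OO | intermediate
3 | (3R)-6-oxo-3-(prop-1-en-2-yl)heptanal | C=C(C)[C@@H](CC=O)CCC(C)=O | intermediate
4 | (3R)-6-oxo-3-(prop-1-en-2-yl)heptanoic acid | C=C(C)[C@@H](CC(=O)O)CCC(C)=O | intermediate
5 | 2-thioxopyridin-1(2H)-yl (3R)-6-oxo-3-(prop-1-en-2-yl)heptanoate (Barton ester; not isolated) | C=C(C)[C@@H](CC(=O)On1ccccc1=S)CCC(C)=O | intermediate
6 | (5S)-5-(iodomethyl)-6-methylhept-6-en-2-one | C=C(C)[C@@H](CI)CCC(C)=O | intermediate
7 | 5-methoxyresorcinol | COc1cc(O)cc(O)c1 | starting material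
8 | 1-methoxy-3,5-bis(methoxymethoxy)benzene | COCOc1cc(OC)cc(OCOC)c1 | intermediate
9 | [4-methoxy-2,6-bis(methoxymethoxy)phenyl]lithium (not isolated) | [Li]c1c(OCOC)cc(OC)cc1OCOC | intermediate
10 | 2-iodo-5-methoxy-1,3-bis(methoxymethoxy)benzene | COCOc1cc(OC)cc(OCOC)c1I | intermediate
11 | [(2S)-5-oxo-2-(prop-1-en-2-yl)hexyl]zinc iodide (not isolated) | C=C(C)[C@@H](C[Zn]I)CCC(C)=O | intermediate
12 | (5R)-5-{[4-methoxy-2,6-bis(methoxymethoxy)phenyl]methyl}-6-methylhept-6-en-2-one | C=C(C)[C@H](CCC(C)=O)Cc1c(OCOC)cc(OC)cc1OCOC | intermediate
13 | (5R)-5-{[4-methoxy-2,6-bis(methoxymethoxy)phenyl]methyl}-2,6-dimethylhept-6-en-2-ol | C=C(C)[C@H](CCC(C)(C)O)Cc1c(OCOC)cc(OC)cc1OCOC | intermediate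
14 | 2-[(2R)-5-hydroxy-5-methyl-2-(prop-1-en-2-yl)hexyl]-5-methoxybenzene-1,3-diol | C=C(C)[C@H](CCC(C)(C)O)Cc1c(O)cc(OC)cc1O | intermediate
15 | 2-[(2R)-5-hydroxy-5-methyl-2-(prop-1-en-2-yl)hexyl]-4-iodo-5-methoxybenzene-1,3-diol (ring A ortho-iodophenol; not isolated) | C=C(C)[C@H](CCC(C)(C)O)Cc1c(O)c(I)c(OC)cc1O | intermediate
16 | 2-[(2R)-5-hydroxy-5-methyl-2-(prop-1-en-2-yl)hexyl]-4-iodo-5-methoxy-1,3-phenylene diacetate | C=C(C)[C@H](CCC(C)(C)O)Cc1c(OC(C)=O)c(I)c(OC)cc1OC(C)=O | intermediate
17 | 2,4-dihydroxybenzaldehyde | O=Cc1ccc(O)cc1O | starting material
18 | 2,4-bis(methoxymethoxy)benzaldehyde | COCOc1ccc(C=O)c(OCOC)c1 | intermediate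
19 | 1-ethynyl-2,4-bis(methoxymethoxy)benzene | C#Cc1ccc(OCOC)cc1OCOC | intermediate
20 | carbon monoxide | [C-]#[O+] | starting material
21 | 4-{3-[2,4-bis(methoxymethoxy)phenyl]prop-2-ynoyl}-2-[(2R)-5-hydroxy-5-methyl-2-(prop-1-en-2-yl)hexyl]-5-methoxy-1,3-phenylene diacetate (not isolated) | C=C(C)[C@H](CCC(C)(C)O)Cc1c(OC(C)=O)c(C(=O)C#Cc2ccc(OCOC)cc2OCOC)c(OC)cc1OC(C)=O | intermediate
22 | 3-[2,4-bis(methoxymethoxy)phenyl]-3-(diethylamino)-1-{2,4-dihydroxy-3-[(2R)-5-hydroxy-5-methyl-2-(prop-1-en-2-yl)hexyl]-6-methoxyphenyl}prop-2-en-1-one (alkene geometry unassigned; not isolated) | C=C(C)[C@H](CCC(C)(C)O)Cc1c(O)c(C(=O)C=C(N(CC)CC)c2ccc(OCOC)cc2OCOC)c(OC)cc1O | intermediate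
23 | 2-[2,4-bis(methoxymethoxy)phenyl]-7-hydroxy-8-[(2R)-5-hydroxy-5-methyl-2-(prop-1-en-2-yl)hexyl]-5-methoxy-4H-chromen-4-one | C=C(C)[C@H](CCC(C)(C)O)Cc1c(O)cc(OC)c2c(=O)cc(-c3ccc(OCOC)cc3OCOC)oc12 | intermediate
24 | 2-(2,4-dihydroxyphenyl)-7-hydroxy-8-[(2R)-5-hydroxy-5-methyl-2-(prop-1-en-2-yl)hexyl]-5-methoxy-4H-chromen-4-one | C=C(C)[C@H](CCC(C)(C)O)Cc1c(O)cc(OC)c2c(=O)cc(-c3ccc(O)cc3O)oc12 | target

## Step count and least certain steps

Total: 13 steps. Longest linear sequence: 9 steps (steps 1, 2, 3, 6, 7, 8, 9, 12, 13; from 1 to 24).

**Step 12 (key step).** Most likely to go wrong: coupling of the alkyne before CO insertion with later closure to a benzofuran, reductive loss of iodine from the crowded aryl–palladium, or capture of the aroyl–palladium by diethylamine. All compete with CO uptake at one atmosphere. The fallback uses neither palladium nor CO; it sets out from 13 and 19 and comes back at 24. Treatment of 13 with n-BuLi (one equivalent for the alkoxide, one for ring lithiation between the MOM ether and the methoxyl) and DMF should give the aldehyde F1. The lithium acetylide of 19 should add to it to give the propargylic alcohol F2, and MnO2 should oxidise this to the ynone F3. Acid methanolysis (p-TsOH, MeOH, 40 °C) should then strip all four MOM groups while the freed C8a hydroxyl closes on the ynone, giving 24 directly.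

**Step 3.** Most likely to go wrong: interception of the primary radical by the thiocarbonyl group of 5 in place of iodine transfer, or slow trapping that lets the homoallyl radical close and reopen with a vinyl shift, which would erase the stereocentre. The fallback sets out from 4 and comes back at 12, passing over step 6 as well. Acid 4 is converted with N-hydroxyphthalimide and N,N′-diisopropylcarbodiimide into the N-hydroxyphthalimide ester F4. Aryllithium 9 and ZnCl2 give the arylzinc chloride F5. Decarboxylative arylation of F4 with F5 under Fe(acac)3 and 1,2-bis(diphenylphosphino)benzene in THF at rt should give 12.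

**Step 6.** Most likely to go wrong: β-hydride elimination from the alkyl–palladium intermediate at the allylic tertiary C–H, giving a diene, or slow transmetalation to the di-ortho-substituted aryl–palladium. The fallback is a polar alkylation; it sets out from 6 and 8 and comes back at 14. MeMgBr at −78 °C, where the primary iodide is inert, converts 6 into the hydroxy iodide F6. Et3SiOTf and 2,6-lutidine give the silyl ether F7, which is needed because a free alkoxide could close a tetrahydropyran on the iodide. Aryllithium 9 (from 8) in THF–DMPU, −78 °C → rt, should displace iodide to give the alkylated arene F8; elimination is the competing process and is the reason this is not the main route. The conditions of step 8 remove the silyl and MOM groups together and return 14.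

**Step 9.** Most likely to go wrong: a second iodination at C6, or iodonium formation at the isopropenyl group with capture by a neighbouring hydroxyl, since the free resorcinol and the alkene both answer to electrophilic iodine. The fallback sets out from 13 and comes back at 15. n-BuLi (2 equiv), THF, 0 °C, then I2, places a single iodine by directed lithiation and gives the aryl iodide F9. The conditions of step 8 free the phenols to 15, which is acetylated as in the second stage of step 9.

**Step 13.** Most likely to go wrong: protonation of the isopropenyl group or ionisation of the tertiary alcohol, followed by chroman closure through the C7 hydroxyl or addition of methanol. The ring B acetals on the electron-poor flavone need the longest acid exposure of the route. The fallback replaces protic solvolysis by silyl transfer; it sets out from 23 and comes back at 24. Me3SiOTf and 2,2′-bipyridyl in CH2Cl2 at 0 °C should exchange the two aryl MOM ethers for trimethylsilyl ethers under buffered, non-protic conditions and silylate the two free hydroxyls, giving the tetrakis(trimethylsilyl) ether F10. K2CO3 in MeOH then removes all four silyl groups.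

## Further compounds

F1 | step 12 | 3-[(2R)-5-hydroxy-5-methyl-2-(prop-1-en-2-yl)hexyl]-6-methoxy-2,4-bis(methoxymethoxy)benzaldehyde | C=C(C)[C@H](CCC(C)(C)O)Cc1c(OCOC)c(C=O)c(OC)cc1OCOC
F2 | step 12 | 3-[2,4-bis(methoxymethoxy)phenyl]-1-{3-[(2R)-5-hydroxy-5-methyl-2-(prop-1-en-2-yl)hexyl]-6-methoxy-2,4-bis(methoxymethoxy)phenyl}prop-2-yn-1-ol (carbinol centre unassigned) | C=C(C)[C@H](CCC(C)(C)O)Cc1c(OCOC)c(C(O)C#Cc2ccc(OCOC)cc2OCOC)c(OC)cc1OCOC
F3 | step 12 | 3-[2,4-bis(methoxymethoxy)phenyl]-1-{3-[(2R)-5-hydroxy-5-methyl-2-(prop-1-en-2-yl)hexyl]-6-methoxy-2,4-bis(methoxymethoxy)phenyl}prop-2-yn-1-one | C=C(C)[C@H](CCC(C)(C)O)Cc1c(OCOC)c(C(=O)C#Cc2ccc(OCOC)cc2OCOC)c(OC)cc1OCOC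
F4 | step 3 | 1,3-dioxoisoindolin-2-yl (3R)-6-oxo-3-(prop-1-en-2-yl)heptanoate | C=C(C)[C@@H](CC(=O)ON1C(=O)c2ccccc2C1=O)CCC(C)=O
F5 | step 3 | [4-methoxy-2,6-bis(methoxymethoxy)phenyl]zinc chloride | Cl[Zn]c1c(OCOC)cc(OC)cc1OCOC
F6 | step 6 | (5S)-5-(iodomethyl)-2,6-dimethylhept-6-en-2-ol | C=C(C)[C@@H](CI)CCC(C)(C)O
F7 | step 6 | triethyl{[(5S)-5-(iodomethyl)-2,6-dimethylhept-6-en-2-yl]oxy}silane | C=C(C)[C@@H](CI)CCC(C)(C)O[Si](CC)(CC)CC
F8 | step 6 | triethyl{[(5R)-5-{[4-methoxy-2,6-bis(methoxymethoxy)phenyl]methyl}-2,6-dimethylhept-6-en-2-yl]oxy}silane | C=C(C)[C@H](CCC(C)(C)O[Si](CC)(CC)CC)Cc1c(OCOC)cc(OC)cc1OCOC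
F9 | step 9 | (5R)-5-{[3-iodo-4-methoxy-2,6-bis(methoxymethoxy)phenyl]methyl}-2,6-dimethylhept-6-en-2-ol | C=C(C)[C@H](CCC(C)(C)O)Cc1c(OCOC)c(I)c(OC)cc1OCOC
F10 | step 13 | tetrakis(trimethylsilyl) ether of 24 (silyl on O7, O2′, O4′ and the tertiary oxygen) | C=C(C)[C@H](CCC(C)(C)O[Si](C)(C)C)Cc1c(O[Si](C)(C)C)cc(OC)c2c(=O)cc(-c3ccc(O[Si](C)(C)C)cc3O[Si](C)(C)C)oc12
A1 | alternative 1 | (5R)-2-methyl-5-(prop-1-en-2-yl)-2-(triethylsilyloxy)-8-(triisopropylsilyloxy)oct-7-yne (chain-bearing siloxyalkyne) | C=C(C)[C@H](CCC(C)(C)O[Si](CC)(CC)CC)CC#CO[Si](C(C)C)(C(C)C)C(C)C
A2 | alternative 1 | 3-methoxycyclobut-2-en-1-one | COC1=CC(=O)C1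
A3 | alternative 1 | ring A phenol with the chain (tertiary oxygen as triethylsilyl ether) at C8, free hydroxyl at C8a, triisopropylsilyl ether at C7 and methyl ether at C5 | C=C(C)[C@H](CCC(C)(C)O[Si](CC)(CC)CC)Cc1c(O)cc(OC)cc1O[Si](C(C)C)(C(C)C)C(C)C
A4 | alternative 2 | 1,1-dimethoxy-3-(trimethylsilyloxy)buta-1,3-diene carrying the R-configured chain (tertiary oxygen as triethylsilyl ether) on C4 | C=C(C)[C@H](CCC(C)(C)O[Si](CC)(CC)CC)CC=C(O[Si](C)(C)C)C=C(OC)OC
A5 | alternative 2 | 2-[2,4-bis(methoxymethoxy)phenyl]-5-(phenylsulfinyl)-4H-pyran-4-one (sulfur centre unassigned) | O=c1cc(-c2ccc(OCOC)cc2OCOC)occ1S(=O)c1ccccc1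
A6 | alternative 2 | 7-hydroxy-5-methoxy-8-alkylflavone with ring B as bis-MOM ether and the tertiary oxygen as triethylsilyl ether | C=C(C)[C@H](CCC(C)(C)O[Si](CC)(CC)CC)Cc1c(O)cc(OC)c2c(=O)cc(-c3ccc(OCOC)cc3OCOC)oc12
A7 | alternative 3 | methyl 6-[2,4-bis(methoxymethoxy)phenyl]-4-oxo-4H-pyran-3-carboxylate carrying on C2 the chain lengthened by one CH2 (chain stereocentre arranged as in 24, tertiary oxygen as triethylsilyl ether) | C=C(C)[C@H](CCC(C)(C)O[Si](CC)(CC)CC)CCc1oc(-c2ccc(OCOC)cc2OCOC)cc(=O)c1C(=O)OC
A8 | alternative 3 | 5,7-dihydroxy-8-alkylflavone with ring B as bis-MOM ether and the tertiary oxygen as triethylsilyl ether | C=C(C)[C@H](CCC(C)(C)O[Si](CC)(CC)CC)Cc1c(O)cc(O)c2c(=O)cc(-c3ccc(OCOC)cc3OCOC)oc12
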